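## Structural features

Isospiculoic acid A is a trans-fused bicyclo[4.3.0]nonene. A cyclohexene (C3a, C4, C5, C6, C7, C7a; C6=C7 trisubstituted, ethyl on C7) shares the C3a–C7a bond with a cyclopentanone whose carbonyl C2 lies between C1 (ethyl) and C3 (methyl). Six stereocentres are contiguous: C1–C7a–C3a–C3 around the five-membered ring and C3a–C4–C5 in the six-membered ring. C4 and C5 are adjacent quaternary carbons, each with an ethyl group on one face (called β here) and, cis to each other on the α face, the carboxyl carbon (C4) and the α-carbon of an (E)-styryl group (C5). C3a–H is α and C7a–H is β; the C1 ethyl is β and the C3 methyl α. Fragile points are the epimerisable C1 and C3, the styryl and ring alkenes (no dissolving metal, ozone or hydrogenation once they are present), and the one-carbon arms on C4 and C5, which become β-dicarbonyl units whenever C3a or C6 is a ketone. The real difficulty is the cis pair of quaternary centres with two differentiated one-carbon arms and the relay of their configuration to the ring fusion. The key step uses the fact that the C4 carboxyl carbon and the C5 styryl α-carbon are the two ends of a cleaved cyclobutene cis-fused across C4–C5, which is the acetylene adduct of a cyclohexenone with its carbonyl at C3a and a controlling oxygen at C6.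

## Logic of the disconnections

**33 back to 31.** No skeletal bond is cut. The acid is carried as the methyl ester and the C2 ketone as a dioxolane. The ketal removes every enolisable position of the five-membered ring, which locks C1 and C3 and makes C7 the only site for enolate chemistry. The forward step must cleave a hindered ester at the methyl group and hydrolyse the ketal without epimerising C1 or C3.

**31 back to 30, then to 28 and 29.** The C6–H bond is traced to an enol triflate and the styryl C=C bond to an aldehyde on C5. The triflate keeps the future C6=C7 alkene in an ozone-resistant form during ring cleavage. The forward steps need an (E)-selective olefination of a neopentyl aldehyde and a reduction of a hindered triflate that spares the styrene.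

**28 back to 26.** The ester carbon on C4 and the aldehyde carbon on C5 are reconnected as the C=C bond of a cyclobutene. One alkene then stands for both arms. The forward cleavage must put the carbonyl oxide on the C4 arm; the electron-poor triflyloxy-alkenyl carbon next to C5 is there to bias it.

**26 back to 25, then to 23 and 24.** The C6–O enol bond and the C7–ethyl bond are cut. With C5 quaternary and C2 masked, the C6 ketone can enolise only toward C7, so alkylation and triflation are regiochemically fixed and the C7 configuration does not matter.

**23 back to 20 (through 22 and 21).** These are functional-group changes only. The C6 oxygen that steered the key step is reused as the ketone. C6 must be sp2 before the cyclobutene is opened, because a β oxygen on C6 is syn to the C4 ethyl.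

**20 back to 19.** The C3a–H and C3–H bonds are removed to give the enone. A dissolving-metal reduction sets the trans fusion; it must come while the two arms are still a cyclobutene, which is inert to it.

**19 back to 16, then to 10 and 14.** The C3=C3a bond (aldol condensation) and the C7a–C1 bond (conjugate addition) are cut. All five carbons of C1–C3 with their substituents come from 14. The forward steps need attack at C7a from the α face and no equilibration at C7a afterwards.

**14 back to 11 and 12.** The C=C bond of the nitroalkene is cut by a nitroaldol and dehydration.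

**10 back to 8 and 9 (key).** The C4–C and C5–C bonds of the cyclobutene are cut. Both quaternary centres and their cis relationship come from one step on a simple enone. The forward step needs addition anti to the C6 silyloxy group.

**8 back to 5 and 6, then 5 to 4, 3, 2 and 1.** The C5–ethyl bond is formed by 1,2-addition and carbonyl transposition, and the C6–O bond by α′-hydroxylation of the vinylogous ester. The single stereocentre is obtained by resolution of 3. Oxygenating before the transposition avoids any regiochemical ambiguity.

## Other disconnections considered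

**Alternative 1:** The cut is through C3a–C7a, C1–C2 and C2–C3. The forward step is a dienyl Pauson–Khand reaction of the open-chain dienyne A2 with CO (for example with [RhCl(CO)2]2), giving the bicyclic enone ester A1 with both rings closed at once.
- In its favour: the C6=C7 alkene and the C7 ethyl are already in the diene, the two arms on C4 and C5 are introduced separately so nothing has to be differentiated, and only a conjugate reduction and an ester cleavage remain. On these points it is better than the chosen plan, which spends five steps on the alkene and relies on a regioselective ring cleavage.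
- Against it: A2 must contain the two adjacent quaternary stereocentres in an open chain, where no ring enforces the cis relationship, so the hardest part of the target moves into the precursor. The tether closes a six-membered ring through a fully substituted C4–C5 unit, and C7a is controlled only by conformational preference in the metallacycle. The final enone reduction to the trans fusion must be done with the styryl group present, which excludes dissolving metals.
- Comparison: the metal-mediated closure is sensitive to steric load, whereas the excited-state addition is not. Step economy after the key step is better for A1; before it, it is probably worse.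

**Alternative 2:** The cut is through C5–C6 and C3a–C4. The forward step is a Diels–Alder reaction of the silyloxy diene A4 with the tetrasubstituted alkene of the menthyloxybutenolide A5, followed by acid work-up to the cis-fused enone A3.
- In its favour: the arms arrive already differentiated (lactone carbonyl on C4, acetal carbon on C5), which is a clear advantage over the chosen plan. The menthyloxy acetal gives absolute control without a resolution, which is equal or better. The C7 ketone of A3 would allow the C7 ethyl to be introduced by cross-coupling of an enol triflate, shorter than alkylation, triflation and reduction. The enone also offers C3a as a conjugate acceptor for the five-membered ring.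
- Against it: a ground-state [4+2] addition onto a tetrasubstituted, singly activated alkene that creates two adjacent quaternary centres is expected to be very slow, and the forcing conditions needed (pressure, Lewis acid) threaten the diene and the acetal.
- Comparison: both plans fix the cis relationship by ring fusion. Mechanistically the concerted thermal reaction suffers from the steric compression that the stepwise triplet reaction tolerates. Step economy would be similar or better for A3 if the cycloaddition proceeds.

**Alternative 3:** The cut is through C5–C6. The forward step is an intramolecular Heck reaction of the alkenyl iodide A7 (Pd(OAc)2, phosphine, base): 6-exo carbopalladation of the trisubstituted alkene on the C4 arm and β-hydride elimination toward the benzylic carbon, giving the methyl ester A6 one step from the target.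
- In its favour: the styryl group is unveiled by the ring closure itself, so neither an olefination nor the clash between styrene and dissolving metal arises. The elimination has one direction only, and the end game is shorter than in the chosen plan. These points are equal or better.
- Against it: C4 must be set as a quaternary stereocentre on a side chain. The carbopalladation must then create a quaternary carbon next to it with the correct face, and nothing but conformational preference makes the carboxyl and styryl groups cis. The alkene geometry in A7 must also be controlled.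
- Comparison: the chosen plan guarantees the cis relationship structurally. The Heck plan is more convergent but rests on an uncertain diastereoselection at the most congested bond.

Key step: step 6

Remarks on the chemistry:
- Ring positions are given throughout in the hexahydroindene numbering of the target (C1–C7a), also for the bicyclic precursors. α is the face of the one-carbon arms on C4 and C5; β is the face of the C4 and C5 ethyl groups.
- (S)-8 and adduct 10 as drawn place the cyclobutene α and the ethyl and silyloxy groups β, which is the arrangement needed for 33; these structures need no correction.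
- Assumption: the 1β-ethyl, 3α-methyl arrangement of 33 is that of the more stable epimers of ketone 20, both groups pseudo-equatorial.
- Two simpler ideas are not used. γ-Oxidation of 2,3-diethylcyclohexenone through its dienol ether is regiochemically ambiguous. Differentiating the arms through a lactol from a C3a alcohol needs hydride delivery from the ethyl-bearing face of the C3a ketone, which is the hindered one.

## Route

Step 1
Reactants: 1 2-ethylcyclohexane-1,3-dione
Product: 2 3-ethoxy-2-ethylcyclohex-2-en-1-one
Conditions: EtOH, p-TsOH·H2O (cat.), PhMe, reflux, Dean–Stark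
Reagents that add atoms: ethanol, CCO
Why: Acid-catalysed enol etherification of a symmetrical cyclic 1,3-dione (vinylogous ester formation) driven by azeotropic removal of water; the two carbonyl groups are equivalent, so one product results.

Step 2
Reactants: 2 3-ethoxy-2-ethylcyclohex-2-en-1-one
Product: 3 (±)-3-ethoxy-2-ethyl-6-hydroxycyclohex-2-en-1-one
Conditions: LiN(i-Pr)2, THF, −78 °C; (±)-trans-2-(phenylsulfonyl)-3-phenyloxaziridine, −78 °C; aq. NH4Cl
Reagents that add atoms: 2-(phenylsulfonyl)-3-phenyloxaziridine, O=S(=O)(c1ccccc1)N1OC1c1ccccc1
Why: Kinetic deprotonation of a 3-alkoxyenone occurs at the α′ carbon and the enolate is oxidised by the N-sulfonyloxaziridine (Davis hydroxylation); the oxygen is thereby fixed on the future C6 before the carbonyl transposition.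

Step 3
Reactants: 3 (±)-3-ethoxy-2-ethyl-6-hydroxycyclohex-2-en-1-one
Product: 4 (S)-3-ethoxy-2-ethyl-6-hydroxycyclohex-2-en-1-one
Conditions: lipase from Burkholderia cepacia (immobilised), vinyl acetate, t-BuOMe, 30 °C, taken past half conversion
Reagents that add atoms: none
Why: Lipase-catalysed kinetic resolution by transesterification; by the empirical size rule for secondary alcohols the (R)-alcohol should be acetylated faster, so the (S)-alcohol should remain and can be brought to high enantiomeric purity by going past half conversion (configuration to be confirmed through Mosher esters).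

Step 4
Reactants: 4 (S)-3-ethoxy-2-ethyl-6-hydroxycyclohex-2-en-1-one
Product: 5 (S)-6-(tert-butyldimethylsilyloxy)-3-ethoxy-2-ethylcyclohex-2-en-1-one
Conditions: t-BuMe2SiCl, imidazole, DMF, 23 °C
Reagents that add atoms: tert-butyldimethylsilyl chloride, CC(C)(C)[Si](C)(C)Cl
Why: Imidazole-mediated silylation of a secondary alcohol; the bulky silyl ether is the later facial control element and survives organometallic and dissolving-metal steps.

Step 5
Reactants: 5 (S)-6-(tert-butyldimethylsilyloxy)-3-ethoxy-2-ethylcyclohex-2-en-1-one; 6 ethylmagnesium bromide
Product: 8 (S)-4-(tert-butyldimethylsilyloxy)-2,3-diethylcyclohex-2-en-1-one, via tertiary allylic alcohol 7 (not isolated)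
Conditions: EtMgBr, CeCl3, THF, −78 → 0 °C; then 1 M HCl, THF, 0 °C
Reagents that add atoms: water, O
Why: Stork–Danheiser transposition: the organocerium reagent from 6 adds 1,2 to the vinylogous ester carbonyl without enolising the α-silyloxy ketone, and cold dilute acid ionises 7, hydrolyses the enol ether and gives the transposed enone; the stereocentre is untouched and becomes C6.

Step 6
Reactants: 8 (S)-4-(tert-butyldimethylsilyloxy)-2,3-diethylcyclohex-2-en-1-one; 9 acetylene
Product: 10 (1R,5S,6S)-5-(tert-butyldimethylsilyloxy)-1,6-diethylbicyclo[4.2.0]oct-7-en-2-one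
Conditions: hν (medium-pressure Hg lamp, uranium-glass filter, λ ≥ 350 nm), acetylene (saturated solution, slow stream), CH2Cl2, −70 °C, stopped short of full conversion
Reagents that add atoms: none
Why: Excitation of the enone (n→π*) and intersystem crossing give the twisted triplet, which adds to acetylene stepwise: the first C–C bond forms at an enone carbon, and the triplet 1,4-diradical (alkyl radical plus vinyl radical) undergoes spin inversion and collapses to the cyclobutene. The closest known reaction type is the [2+2] photocycloaddition of cyclohexenones, 2,3-dialkyl ones included, to alkynes. The one new ring, the cyclobutene, is closed by radical recombination within the 1,4-diradical, and on a six-membered enone only the cis fusion is expected because a trans-fused cyclobutene is too strained; this fixes C4 relative to C5 with both ethyl groups on one face. C5 is set by approach of acetylene anti to the silyloxy group on the neighbouring C6: allylic strain with the C5 ethyl holds that group pseudo-axial, where it covers one face of the C4=C5 bond. C4 follows from the cis ring closure, so the single carbinol centre of 8 controls both quaternary carbons. The step needs facial selectivity, secured by the bulky silyl ether next to the β-carbon, and freedom from secondary photoreactions of the β,γ-unsaturated ketone 10 (1,3-acyl shift), for which the long-wavelength filter, low temperature, a non-sensitising solvent and incomplete conversion are chosen.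

Step 7
Reactants: 11 1-nitropropane; 12 propanal
Product: 13 4-nitrohexan-3-ol
Conditions: KOt-Bu (cat.), THF/t-BuOH, 0 → 23 °C
Reagents that add atoms: none
Why: Base-catalysed nitroaldol (Henry) addition; the diastereomer ratio is irrelevant because both stereocentres are removed in the next step.

Step 8
Reactants: 13 4-nitrohexan-3-ol
Product: 14 (E)-3-nitrohex-3-ene
Conditions: MeSO2Cl, Et3N, CH2Cl2, 0 °C
Reagents that add atoms: none
Why: Mesylation and E1cB elimination of a β-nitro alcohol; the trisubstituted nitroalkene is expected as the more stable (E) isomer.

Step 9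
Reactants: 10 (1R,5S,6S)-5-(tert-butyldimethylsilyloxy)-1,6-diethylbicyclo[4.2.0]oct-7-en-2-one; 14 (E)-3-nitrohex-3-ene
Product: 16 1,4-diketone (4-oxohexan-3-yl group on C7a of 10), via lithium nitronate 15 (not isolated)
Conditions: LiN(i-Pr)2, THF, −78 °C; 14, −78 °C; then aq. TiCl3, NH4OAc, THF/H2O, 0 → 23 °C
Reagents that add atoms: water, O
Why: Conjugate addition of a ketone lithium enolate to a nitroalkene, then reductive Nef reaction of the nitronate with TiCl3 (McMurry conditions); C7a is the only enolisable position of 10, and the electrophile should enter from the α face, away from both ethyl groups and with the silyloxy group pseudo-equatorial in the transition state. The new C1 centre is epimerisable and is corrected in step 11.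

Step 10
Reactants: 16 1,4-diketone (4-oxohexan-3-yl group on C7a of 10)
Product: 19 cyclobutene-fused bicyclic enone (C2 ketone; C3=C3a), via lithium aldolate 17 (not isolated), via aldol acetate 18 (not isolated)
Conditions: LiN(i-Pr)2, THF, −78 → −40 °C; Ac2O, −78 → 0 °C; DBU, 23 °C
Reagents that add atoms: none
Why: Kinetic enolisation at the only α-methylene group (C3) and intramolecular aldol addition (5-exo) to the C3a ketone, then acetylation of the aldolate and E1cB elimination. A non-equilibrating base is used because C7a, still α to a ketone in 16, must not epimerise: its epimer would let the silyloxy group sit equatorial and is expected to be the more stable one.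

Step 11
Reactants: 19 cyclobutene-fused bicyclic enone (C2 ketone; C3=C3a)
Product: 20 cyclobutene-fused trans-hydrindan-2-one (3a-H α; 7a-H β; 1β-ethyl; 3α-methyl; 6β-silyloxy)
Conditions: Li, NH3(l)/THF, t-BuOH (1 equiv), −78 °C; NH4Cl; then NaOMe (cat.), MeOH, 23 °C
Reagents that add atoms: none
Why: Dissolving-metal (Birch-type) conjugate reduction: the C3a carbanion is protonated axially on the α face, anti to the C4 ethyl and trans to C7a–H, which gives the trans fusion while the isolated cyclobutene and the silyl ether are inert. Methoxide then equilibrates C1 and C3 to the pseudo-equatorial 1β-ethyl, 3α-methyl epimer.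

Step 12
Reactants: 20 cyclobutene-fused trans-hydrindan-2-one
Product: 21 C2 ethylene ketal of 20
Conditions: Me3SiOCH2CH2OSiMe3, Me3SiOTf (cat.), CH2Cl2, −78 → −20 °C
Reagents that add atoms: 1,2-bis(trimethylsilyloxy)ethane, C[Si](C)(C)OCCO[Si](C)(C)C
Why: Noyori ketalisation under aprotic, low-temperature conditions suited to a hindered ketone; the dioxolane removes every enolisable position of the five-membered ring, so C7 becomes the only site for later enolate chemistry and C1 and C3 stay locked until the last step.

Step 13
Reactants: 21 C2 ethylene ketal of 20
Product: 22 C6 β-alcohol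
Conditions: Bu4NF, THF, 23 → 50 °C; aq. NH4Cl
Reagents that add atoms: none
Why: Fluoride cleavage of the silyl ether; ketal and cyclobutene are unaffected.

Step 14
Reactants: 22 C6 β-alcohol
Product: 23 C6 ketone
Conditions: Dess–Martin periodinane, NaHCO3, CH2Cl2, 23 °C
Reagents that add atoms: none
Why: Dess–Martin oxidation of a hindered secondary alcohol under buffered conditions that leave the ketal intact; C6 becomes sp2, which removes the syn interaction between the C6 oxygen and the C4 ethyl before the four-membered ring is opened.

Step 15
Reactants: 23 C6 ketone; 24 iodoethane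
Product: 25 7-ethyl C6 ketone
Conditions: LiN(i-Pr)2, THF, −78 °C; EtI, DMPU, −78 → 0 °C
Reagents that add atoms: none
Why: Enolate alkylation: C5 is quaternary and C2 is protected, so the lithium enolate can form only toward C7; the configuration at C7 is immaterial because the centre becomes sp2 in step 16.

Step 16
Reactants: 25 7-ethyl C6 ketone
Product: 26 C6 enol triflate (C6=C7 with ethyl on C7)
Conditions: KN(SiMe3)2, THF, −78 → 0 °C; PhNTf2, −78 → 23 °C
Reagents that add atoms: N-phenylbis(trifluoromethanesulfonimide), O=S(=O)(N(c1ccccc1)S(=O)(=O)C(F)(F)F)C(F)(F)F
Why: Deprotonation of the remaining C7–H gives the only possible enolate, which is O-sulfonylated; the enol triflate stores the future C6=C7 alkene in an electron-poor form that should resist ozone.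

Step 17
Reactants: 26 C6 enol triflate (C6=C7 with ethyl on C7)
Product: 28 C4 methyl ester C5 aldehyde, via methoxy hydroperoxide 27 (not isolated)
Conditions: O3 (1 equiv, Sudan Red 7B as indicator), CH2Cl2/MeOH, NaHCO3, −78 °C; then Ac2O, Et3N, CH2Cl2, 0 → 23 °C
Reagents that add atoms: ozone, [O-][O+]=O; methanol, CO
Why: Ozonolysis in methanol with dehydration of the methoxy hydroperoxide (Schreiber terminal differentiation): ozone should attack the strained cyclobutene and not the electron-poor enol triflate. The primary ozonide should fragment so that the carbonyl oxide, trapped by MeOH and turned into the methyl ester by Ac2O/Et3N, forms on the C4 arm, remote from the electron-withdrawing triflyloxy-alkenyl carbon on C5; the C5 arm is left as the aldehyde, and any regioisomer would be separable.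

Step 18
Reactants: 28 C4 methyl ester C5 aldehyde; 29 diethyl benzylphosphonate
Product: 30 (E)-styryl enol triflate
Conditions: NaH, THF, 0 → 50 °C
Reagents that add atoms: none
Why: Horner–Wadsworth–Emmons olefination of a non-enolisable neopentyl aldehyde with the benzylphosphonate anion, which should give the (E)-styrene; the ketal prevents aldol reactions of the five-membered ring ketone.

Step 19
Reactants: 30 (E)-styryl enol triflate
Product: 31 isospiculoic acid A methyl ester C2 ethylene ketal
Conditions: Pd(OAc)2 (cat.), PPh3, HCO2H, Et3N, DMF, 60 °C
Reagents that add atoms: none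
Why: Palladium-catalysed formate reduction of the enol triflate (oxidative addition, formate decarboxylation, reductive elimination) replaces OTf by H without touching the styryl group, the ester or the ketal, and places the alkene regiospecifically at C6=C7.

Step 20
Reactants: 31 isospiculoic acid A methyl ester C2 ethylene ketal
Product: 33 isospiculoic acid A, via sodium carboxylate 32 (not isolated)
Conditions: NaSEt, DMF, 80 °C; then 1 M HCl, THF, 23 °C
Reagents that add atoms: water, O
Why: SN2 demethylation by thiolate at the methyl group avoids the hindered neopentyl acyl carbon, and mild aqueous acid then hydrolyses the dioxolane; the ketone is exposed only under weakly acidic conditions at room temperature, so C1 and C3 should not epimerise.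

## Compound list

1 | 2-ethylcyclohexane-1,3-dione | CCC1C(=O)CCCC1=O | starting material
2 | 3-ethoxy-2-ethylcyclohex-2-en-1-one | CCOC1=C(CC)C(=O)CCC1 | intermediate
3 | (±)-3-ethoxy-2-ethyl-6-hydroxycyclohex-2-en-1-one | CCOC1=C(CC)C(=O)C(O)CC1 | intermediate
4 | (S)-3-ethoxy-2-ethyl-6-hydroxycyclohex-2-en-1-one | CCOC1=C(CC)C(=O)[C@@H](O)CC1 | intermediate
5 | (S)-6-(tert-butyldimethylsilyloxy)-3-ethoxy-2-ethylcyclohex-2-en-1-one | CCOC1=C(CC)C(=O)[C@@H](O[Si](C)(C)C(C)(C)C)CC1 | intermediate
6 | ethylmagnesium bromide | CC[Mg]Br | starting material
7 | (6S)-6-(tert-butyldimethylsilyloxy)-3-ethoxy-1,2-diethylcyclohex-2-en-1-ol, both C1 epimers (not isolated) | CCOC1=C(CC)C(O)(CC)[C@@H](O[Si](C)(C)C(C)(C)C)CC1 | intermediate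
8 | (S)-4-(tert-butyldimethylsilyloxy)-2,3-diethylcyclohex-2-en-1-one | CCC1=C(CC)[C@@H](O[Si](C)(C)C(C)(C)C)CCC1=O | intermediate
9 | acetylene | C#C | starting material
10 | (1R,5S,6S)-5-(tert-butyldimethylsilyloxy)-1,6-diethylbicyclo[4.2.0]oct-7-en-2-one (C3a ketone, cyclobutene α, C6 silyloxy β) | O=C1CC[C@H](O[Si](C)(C)C(C)(C)C)[C@@]2(CC)C=C[C@@]12CC | intermediate
11 | 1-nitropropane | CCC[N+](=O)[O-] | starting material
12 | propanal | CCC=O | starting material
13 | 4-nitrohexan-3-ol (diastereomer mixture) | CCC(O)C(CC)[N+](=O)[O-] | intermediate
14 | (E)-3-nitrohex-3-ene | CC/C=C(\CC)[N+](=O)[O-] | intermediate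
15 | lithium nitronate of the Michael adduct, side chain on C7a α (not isolated) | O=C1[C@@H]([C@@H](CC)C(CC)=[N+]([O-])[O-])C[C@H](O[Si](C)(C)C(C)(C)C)[C@@]2(CC)C=C[C@@]12CC.[Li+] | intermediate
16 | 5-(tert-butyldimethylsilyloxy)-1,6-diethyl-3-(4-oxohexan-3-yl)bicyclo[4.2.0]oct-7-en-2-one, side chain on C7a α, C1 drawn as in 33 (its epimer is equally usable) | O=C1[C@@H]([C@@H](CC)C(=O)CC)C[C@H](O[Si](C)(C)C(C)(C)C)[C@@]2(CC)C=C[C@@]12CC | intermediate
17 | lithium aldolate, C3–C3a bond formed, C3a–O−, C3 and C3a unassigned (not isolated) | C1[C@H](O[Si](C)(C)C(C)(C)C)[C@]4(CC)[C@@](CC)(C=C4)C2([O-])[C@H]1[C@@H](CC)C(=O)C2C.[Li+] | intermediate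
18 | C3a acetate of the aldol (not isolated) | C1[C@H](O[Si](C)(C)C(C)(C)C)[C@]4(CC)[C@@](CC)(C=C4)C2(OC(C)=O)[C@H]1[C@@H](CC)C(=O)C2C | intermediate
19 | bicyclic enone: C2 ketone, C3=C3a, 1β-ethyl, 3-methyl, 4β,5β-diethyl, C4–C5 bridged on the α face by CH=CH, 6β-silyloxy, 7a-H β | C1[C@H](O[Si](C)(C)C(C)(C)C)[C@]4(CC)[C@@](CC)(C=C4)C=2[C@H]1[C@@H](CC)C(=O)C=2C | intermediate
20 | trans-hydrindan-2-one: 3a-H α, 7a-H β, 1β-ethyl, 3α-methyl, 4β,5β-diethyl, 4α,5α CH=CH bridge, 6β-silyloxy | C1[C@H](O[Si](C)(C)C(C)(C)C)[C@]4(CC)[C@@](CC)(C=C4)[C@H]2[C@H]1[C@@H](CC)C(=O)[C@@H]2C | intermediate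
21 | C2 ethylene ketal (spiro-1,3-dioxolane) of 20 | C1[C@H](O[Si](C)(C)C(C)(C)C)[C@]4(CC)[C@@](CC)(C=C4)[C@H]2[C@H]1[C@@H](CC)C3(OCCO3)[C@@H]2C | intermediate
22 | C6 β-alcohol of 21 | C1[C@H](O)[C@]4(CC)[C@@](CC)(C=C4)[C@H]2[C@H]1[C@@H](CC)C3(OCCO3)[C@@H]2C | intermediate
23 | C6 ketone (C2 ketal, cyclobutene intact) | C1C(=O)[C@]4(CC)[C@@](CC)(C=C4)[C@H]2[C@H]1[C@@H](CC)C3(OCCO3)[C@@H]2C | intermediate
24 | iodoethane | CCI | starting material
25 | 7-ethyl C6 ketone, C7 epimers | CCC1C(=O)[C@]4(CC)[C@@](CC)(C=C4)[C@H]2[C@H]1[C@@H](CC)C3(OCCO3)[C@@H]2C | intermediate
26 | enol triflate: C6(OTf)=C7(Et), C2 ketal, cyclobutene intact | CCC1=C(OS(=O)(=O)C(F)(F)F)[C@]4(CC)[C@@](CC)(C=C4)[C@H]2[C@H]1[C@@H](CC)C3(OCCO3)[C@@H]2C | intermediate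
27 | C4 arm CH(OMe)OOH, C5 arm CHO (not isolated) | CCC1=C(OS(=O)(=O)C(F)(F)F)[C@](C=O)(CC)[C@@](CC)(C(OC)OO)[C@H]2[C@H]1[C@@H](CC)C3(OCCO3)[C@@H]2C | intermediate
28 | C4 methyl ester, C5 aldehyde, C6 enol triflate, C2 ketal | CCC1=C(OS(=O)(=O)C(F)(F)F)[C@](C=O)(CC)[C@@](CC)(C(=O)OC)[C@H]2[C@H]1[C@@H](CC)C3(OCCO3)[C@@H]2C | intermediate
29 | diethyl benzylphosphonate | CCOP(=O)(Cc1ccccc1)OCC | starting material
30 | C5 (E)-styryl, C4 methyl ester, C6 enol triflate, C2 ketal | CCC1=C(OS(=O)(=O)C(F)(F)F)[C@](/C=C/c2ccccc2)(CC)[C@@](CC)(C(=O)OC)[C@H]2[C@H]1[C@@H](CC)C3(OCCO3)[C@@H]2C | intermediate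
31 | isospiculoic acid A methyl ester, C2 ethylene ketal | CCC1=C[C@](/C=C/c2ccccc2)(CC)[C@@](CC)(C(=O)OC)[C@H]2[C@H]1[C@@H](CC)C3(OCCO3)[C@@H]2C | intermediate
32 | sodium carboxylate of the C2 ketal acid (not isolated) | CCC1=C[C@](/C=C/c2ccccc2)(CC)[C@@](CC)(C(=O)[O-])[C@H]2[C@H]1[C@@H](CC)C3(OCCO3)[C@@H]2C.[Na+] | intermediate
33 | isospiculoic acid A | CCC1=C[C@](/C=C/c2ccccc2)(CC)[C@@](CC)(C(=O)O)[C@H]2[C@H]1[C@@H](CC)C(=O)[C@@H]2C | target

## Step count and least certain steps

Total step count: 20. Longest linear sequence: 18 (steps 1–6 and 9–20; steps 7 and 8 make the nitroalkene on a side branch).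

**Step 6 (key step).** The most likely failures are incomplete facial discrimination by the silyloxy group, slow trapping of the hindered triplet by dilute acetylene, and further photoisomerisation of the β,γ-unsaturated ketone formed. Fallback: enone 8 is irradiated with (Z)-1,2-dichloroethene, a more concentrated and more reactive partner whose adduct is a saturated ketone and so photostable. This gives the dichlorocyclobutane adduct F1. Reductive elimination with zinc dust in hot ethanol removes both chlorine atoms and returns to the route at 10.

**Step 9.** The hindered enolate may transfer a proton from the allylic position of 14 instead of adding, and facial selectivity at C7a may be incomplete. Fallback: the enolate of 10 is alkylated with 1-bromobut-2-yne, an unhindered SN2 partner, to give the C7a butynyl ketone F2. Carbonyl-assisted hydration (NaAuCl4 cat., aq. MeOH) gives the 1,4-diketone without the C1 ethyl, F3. Ring closure as in step 10 gives the enone with a C1 methylene, F4, and reduction as in step 11 gives the hydrindanone with a C1 methylene, F5. Kinetic enolisation of F5 toward the C1 methylene (LiN(i-Pr)2) and alkylation with 24, followed by methoxide equilibration, returns to the route at 20.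

**Step 10.** The aldol addition to the hindered C3a ketone may be reversible, so that on warming the enolate persists and C7a drifts to its more stable epimer. Fallback: 16 is converted with LiN(i-Pr)2 and Me3SiCl into the C2 trimethylsilyl enol ether F6. TiCl4 in CH2Cl2 at −78 °C closes the ring by an intramolecular Mukaiyama aldol addition to the tertiary aldol F7. Acetylation and DBU elimination return to the route at 19.

**Step 11.** Protonation of the C3a carbanion may occur from the β face and give the cis fusion, or the ketone may be over-reduced. Fallback: 19 is reduced by hydride conjugate addition with [(Ph3P)CuH]6 in wet toluene. This delivers hydride to C3a kinetically from the α face, anti to the C4 ethyl, and after work-up and methoxide equilibration returns to the route at 20. This fallback makes no new compound (F0).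

**Step 17.** The primary ozonide may fragment in the opposite sense, so that the ester ends up on the C5 arm. Attack of ozone on the enol triflate is a lesser risk. Fallback: if the carbonyl oxide prefers the C5 arm, 26 is ozonised in MeOH/CH2Cl2 with p-TsOH and worked up with NaHCO3 and Me2S. The directly formed C4 aldehyde becomes its dimethyl acetal and the C5 hydroperoxide is reduced to the aldehyde, giving the C4 dimethyl acetal C5 aldehyde F8. Olefination as in step 18 gives the styryl acetal triflate F9, and formate reduction as in step 19 gives the styryl acetal alkene F10. Aqueous HCl in THF removes the acetal and the ketal to give the keto aldehyde F11. Pinnick oxidation (NaClO2, NaH2PO4, 2-methylbut-2-ene) returns to the route at 33.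

## Further compounds

F1 | step 6 | 5-(tert-butyldimethylsilyloxy)-7,8-dichloro-1,6-diethylbicyclo[4.2.0]octan-2-one (chlorine-bearing centres unassigned) | O=C1CC[C@H](O[Si](C)(C)C(C)(C)C)[C@@]2(CC)C(Cl)C(Cl)[C@@]12CC
F2 | step 9 | 3-(but-2-yn-1-yl)-5-(tert-butyldimethylsilyloxy)-1,6-diethylbicyclo[4.2.0]oct-7-en-2-one (side chain on C7a, α) | O=C1[C@@H](CC#CC)C[C@H](O[Si](C)(C)C(C)(C)C)[C@@]2(CC)C=C[C@@]12CC
F3 | step 9 | 5-(tert-butyldimethylsilyloxy)-1,6-diethyl-3-(2-oxobutyl)bicyclo[4.2.0]oct-7-en-2-one | O=C1[C@@H](CC(=O)CC)C[C@H](O[Si](C)(C)C(C)(C)C)[C@@]2(CC)C=C[C@@]12CC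
F4 | step 9 | bicyclic enone as 19 with a C1 methylene | C1[C@H](O[Si](C)(C)C(C)(C)C)[C@]4(CC)[C@@](CC)(C=C4)C=2[C@H]1CC(=O)C=2C
F5 | step 9 | trans-hydrindan-2-one as 20 with a C1 methylene | C1[C@H](O[Si](C)(C)C(C)(C)C)[C@]4(CC)[C@@](CC)(C=C4)[C@H]2[C@H]1CC(=O)[C@@H]2C
F6 | step 10 | C2 trimethylsilyl enol ether of 16 (C2=C3, geometry unassigned) | O=C1[C@@H]([C@@H](CC)C(O[Si](C)(C)C)=CC)C[C@H](O[Si](C)(C)C(C)(C)C)[C@@]2(CC)C=C[C@@]12CC
F7 | step 10 | tertiary aldol, C3a–OH (C3 and C3a unassigned) | C1[C@H](O[Si](C)(C)C(C)(C)C)[C@]4(CC)[C@@](CC)(C=C4)C2(O)[C@H]1[C@@H](CC)C(=O)C2C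
F0 | step 11 | none | none
F8 | step 17 | C4 dimethyl acetal, C5 aldehyde, C6 enol triflate, C2 ketal | CCC1=C(OS(=O)(=O)C(F)(F)F)[C@](C=O)(CC)[C@@](CC)(C(OC)OC)[C@H]2[C@H]1[C@@H](CC)C3(OCCO3)[C@@H]2C
F9 | step 17 | C4 dimethyl acetal, C5 (E)-styryl, C6 enol triflate, C2 ketal | CCC1=C(OS(=O)(=O)C(F)(F)F)[C@](/C=C/c2ccccc2)(CC)[C@@](CC)(C(OC)OC)[C@H]2[C@H]1[C@@H](CC)C3(OCCO3)[C@@H]2C
F10 | step 17 | C4 dimethyl acetal, C5 (E)-styryl, C6=C7 alkene, C2 ketal | CCC1=C[C@](/C=C/c2ccccc2)(CC)[C@@](CC)(C(OC)OC)[C@H]2[C@H]1[C@@H](CC)C3(OCCO3)[C@@H]2C
F11 | step 17 | C4 aldehyde analogue of 33 (C2 ketone free) | CCC1=C[C@](/C=C/c2ccccc2)(CC)[C@@](CC)(C=O)[C@H]2[C@H]1[C@@H](CC)C(=O)[C@@H]2C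
A1 | alternative 1 | bicyclic C3=C3a enone methyl ester | CCC1=C[C@](/C=C/c2ccccc2)(CC)[C@@](CC)(C(=O)OC)C2=C(C)C(=O)[C@H](CC)[C@@H]12
A2 | alternative 1 | methyl (4Z,6E)-2,3,5-triethyl-3-[(E)-2-phenylethenyl]-2-(prop-1-yn-1-yl)nona-4,6-dienoate, C2 and C3 configured as C4 and C5 of the target | CC/C=C/C(CC)=C\[C@](/C=C/c1ccccc1)(CC)[C@@](CC)(C(=O)OC)C#CC
A3 | alternative 2 | cis-fused menthyloxy lactone-acetal cyclohexenone | O=C1C[C@]2(CC)[C@](CC)(C=C1)C(=O)O[C@H]2O[C@@H]3C[C@H](C)CC[C@H]3C(C)C
A4 | alternative 2 | (E)-1-methoxy-3-(trimethylsilyloxy)buta-1,3-diene | CO/C=C/C(=C)O[Si](C)(C)C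
A5 | alternative 2 | 3,4-diethyl-5-(menthyloxy)furan-2(5H)-one | CCC1=C(CC)[C@H](O[C@@H]2C[C@H](C)CC[C@H]2C(C)C)OC1=O
A6 | alternative 3 | isospiculoic acid A methyl ester | CCC1=C[C@](/C=C/c2ccccc2)(CC)[C@@](CC)(C(=O)OC)[C@H]2[C@H]1[C@@H](CC)C(=O)[C@@H]2C
A7 | alternative 3 | trans-2,5-disubstituted cyclopentanone with a (Z)-1-ethyl-2-iodoethenyl group on C7a and, on C3a, the quaternary C4 carrying ethyl, CO2Me and a 1-ethyl-3-phenylprop-1-enyl arm (arm alkene geometry unassigned) | I/C=C(CC)\[C@@H]1[C@@H](CC)C(=O)[C@H](C)[C@H]1[C@](CC)(C(=O)OC)C(CC)=CCc1ccccc1
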